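**Retrosynthetic overview**

- Numbering: ring C1–C14, with C1 the butenolide β-carbon, C2 the lactone O–CH, C3=C4, C7=C8 (ester C19), C11=C12 and C13 the acetoxy carbon; C15, C16 and C17 are the lactone α-carbon, carbonyl and methyl. The plan rests on the five-membered C1=C15 butenolide being the conjugated isomer of a C15=C17 α-methylene lactone, whose C1–C2 bond is the bond made when a 2-(alkoxycarbonyl)allyl metal (C17–C15–C1) adds to a C2 aldehyde.
- Target ⇐ alkene shift C15=C17 → C1=C15 ⇐ silyl/acetate exchange at C13 ⇐ lactonisation of C2–OH onto the C16 ester (second ring) ⇐ 14-membered carbocycle closed at C1–C2 by CrCl2-mediated intramolecular allylation of an open-chain 2-(bromomethyl)enoate enal (first ring).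
- Open chain ⇐ C1–C15 by Morita–Baylis–Hillman reaction of a C1 aldehyde with methyl acrylate, then SN2′ bromination; C13–C14 by Brown allylation of a C13 enal (sets 13S); C11=C12 by Wittig reaction; (Z)-C7=C8 by Still–Gennari olefination of the geranyl acetate-derived C2–C7 aldehyde with an alkylated phosphonoacetate (C8–C11).
- The C13 oxygen is carried as a TBS ether from step 8 to step 16, because a β-acetoxy C1 aldehyde would be prone to β-elimination in the amine-catalysed step 12; the acetate is installed after ring closure.

Key step: step 14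

Assumption: the remote C13 centre is not expected to control the C2 face in the ring closure, so a chiral ligand on chromium is used; whichever ligand enantiomer exposes the Re face of the enal is taken, the sense being checked on a model enal.

**Route**

Step 1
Reactants: 1 geranyl acetate
Product: 2 (2E)-5-(3,3-dimethyloxiran-2-yl)-3-methylpent-2-en-1-yl acetate (racemic 6,7-epoxygeranyl acetate)
Conditions: mCPBA (1.0 equiv), NaHCO3, CH2Cl2, 0 °C
Reagents that add atoms: mCPBA, OOC(=O)c1cccc(Cl)c1
Why: Prilezhaev epoxidation with one equivalent of peracid should go to the electron-rich distal isopropylidene alkene, because the other alkene is deactivated by the allylic acetate; the epoxide centre is racemic and is destroyed in step 2.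

Step 2
Reactants: 2 racemic 6,7-epoxygeranyl acetate
Product: 3 (4E)-6-acetoxy-4-methylhex-4-enal
Conditions: H5IO6 (1.1 equiv), THF/H2O, 0 °C → rt
Reagents that add atoms: none
Why: Periodic acid opens the epoxide to the glycol and cleaves it in the same flask (Malaprade-type glycol cleavage), releasing acetone and leaving the C7 aldehyde with the (E)-C3=C4 alkene and the acetate untouched.

Step 3
Reactants: 4 methyl bis(2,2,2-trifluoroethyl)phosphonoacetate (1.5 equiv); 5 3-bromo-1,1-dimethoxypropane
Product: 6 methyl 2-[bis(2,2,2-trifluoroethoxy)phosphoryl]-5,5-dimethoxypentanoate (racemic)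
Conditions: NaH, DMF, 0 °C; then 5, Bu4NI (cat.), 50 °C
Reagents that add atoms: none
Why: SN2 C-alkylation of the sodium salt of the phosphonoacetate by the primary bromide under iodide catalysis gives the α-substituted Still–Gennari reagent carrying C9–C11; excess 4 suppresses dialkylation and the racemic α-centre is lost in step 4.

Step 4
Reactants: 6 α-alkylated phosphonate; 3 (4E)-6-acetoxy-4-methylhex-4-enal
Product: 7 methyl (2Z,6E)-8-acetoxy-2-(3,3-dimethoxypropyl)-6-methylocta-2,6-dienoate
Conditions: KN(SiMe3)2, 18-crown-6, THF, −78 °C; then 3, −78 °C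
Reagents that add atoms: none
Why: Still–Gennari variant of the Horner–Wadsworth–Emmons olefination, in which the electron-poor trifluoroethyl phosphonate with a dissociated potassium counter-ion eliminates rapidly from the kinetic adduct and should give the (Z)-trisubstituted enoate (ester cis to C6), the C7=C8 geometry of the target.

Step 5
Reactants: 7 dimethyl acetal
Product: 8 methyl (2Z,6E)-8-acetoxy-6-methyl-2-(3-oxopropyl)octa-2,6-dienoate
Conditions: TsOH·H2O (cat.), acetone/H2O, rt
Reagents that add atoms: water, O
Why: Acid-catalysed acetal hydrolysis unmasks the C11 aldehyde much faster than the allylic acetate or the enoate can react.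

Step 6
Reactants: 8 C11 aldehyde; 9 2-(triphenylphosphoranylidene)propanal (1.3 equiv)
Product: 10 methyl (2Z,6E)-8-acetoxy-6-methyl-2-[(3E)-4-methyl-5-oxopent-3-en-1-yl]octa-2,6-dienoate
Conditions: toluene, 80 °C
Reagents that add atoms: none
Why: Wittig olefination with the stabilised formyl ylide is E-selective and stops at the enal because the product aldehyde is conjugated and α-branched, so C12, its methyl and C13 are added with the (E)-C11=C12 alkene.

Step 7
Reactants: 10 C13 enal
Product: 12 methyl (2Z,6E)-8-acetoxy-2-[(3E,5S)-5-hydroxy-4-methylocta-3,7-dien-1-yl]-6-methylocta-2,6-dienoate, via diisopinocampheylborinate ester 11 (not isolated)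
Conditions: B-allyldiisopinocampheylborane of the (+)-α-pinene series (salt-free pentane solution, 1.5 equiv), Et2O, −100 → −78 °C; then HOCH2CH2NH2, rt
Reagents that add atoms: B-allyldiisopinocampheylborane (from (+)-α-pinene), C=CCB([C@@H]1C[C@@H]2C[C@H]([C@H]1C)C2(C)C)[C@@H]1C[C@@H]2C[C@H]([C@H]1C)C2(C)C
Why: Brown asymmetric allylboration through a closed chair transition state, in which the isopinocampheyl groups of this reagent series direct allyl transfer to the Si face of the enal and so set (13S); the enoate and acetate do not react at this temperature and ethanolamine frees the alcohol from the borinate without basic peroxide.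

Step 8
Reactants: 12 (13S)-homoallylic alcohol
Product: 13 methyl (2Z,6E)-8-acetoxy-2-[(3E,5S)-5-(tert-butyldimethylsilyloxy)-4-methylocta-3,7-dien-1-yl]-6-methylocta-2,6-dienoate
Conditions: TBSCl, imidazole, DMF, rt
Reagents that add atoms: TBSCl, CC(C)(C)[Si](C)(C)Cl
Why: Imidazole-promoted silylation of the secondary allylic alcohol proceeds with retention at C13 and provides a C13 oxygen substituent that cannot leave by β-elimination in steps 11–12.

Step 9
Reactants: 13 silyl ether acetate
Product: 14 methyl (2Z,6E)-2-[(3E,5S)-5-(tert-butyldimethylsilyloxy)-4-methylocta-3,7-dien-1-yl]-8-hydroxy-6-methylocta-2,6-dienoate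
Conditions: K2CO3 (cat.), MeOH, 0 °C
Reagents that add atoms: none
Why: Base-catalysed methanolysis (transesterification) removes the primary allylic acetate, while the methyl ester only exchanges with the solvent and the silyl ether is stable.

Step 10
Reactants: 14 C2 allylic alcohol
Product: 15 methyl (2Z,6E)-2-[(3E,5S)-5-(tert-butyldimethylsilyloxy)-4-methylocta-3,7-dien-1-yl]-6-methyl-8-oxoocta-2,6-dienoate
Conditions: MnO2 (excess), CH2Cl2, rt
Reagents that add atoms: none
Why: MnO2 oxidises only the allylic alcohol and should give the (E)-enal without loss of alkene geometry, placing the C2 electrophile for the ring closure.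

Step 11
Reactants: 15 C2 enal with terminal alkene
Product: 17 methyl (2Z,6E)-2-[(3E,5S)-5-(tert-butyldimethylsilyloxy)-4-methyl-7-oxohept-3-en-1-yl]-6-methyl-8-oxoocta-2,6-dienoate, via vicinal diol 16 (not isolated)
Conditions: OsO4 (2 mol %), NMO (1.1 equiv), acetone/H2O, 0 °C; then NaIO4, rt
Reagents that add atoms: N-methylmorpholine N-oxide (oxygen delivered through OsO4), C[N+]1([O-])CCOCC1
Why: Upjohn dihydroxylation followed by periodate cleavage (Lemieux–Johnson-type sequence) should take the unhindered monosubstituted alkene first, because C3=C4 and C7=C8 are electron-poor and C11=C12 is trisubstituted and flanked by the silyloxy-bearing carbon; loss of formaldehyde leaves the C1 aldehyde.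

Step 12
Reactants: 17 C1 aldehyde; 18 methyl acrylate (excess)
Product: 19 methyl 2-methylene-3-hydroxy ester adduct at C1 (C1 carbinol epimers; C13 silyl ether and C2 enal retained)
Conditions: DABCO (1 equiv), 1,4-dioxane/H2O (1:1), rt
Reagents that add atoms: none
Why: Morita–Baylis–Hillman reaction, in which the DABCO–acrylate zwitterion should add to the unhindered saturated C1 aldehyde far faster than to the β,β-disubstituted enal, joining C1 to C15; the new C1 carbinol centre is uncontrolled and is removed in step 13.

Step 13
Reactants: 19 acrylate adduct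
Product: 20 open-chain (Z)-2-(bromomethyl)enoate enal (C17 bromide, C1=C15, C13 silyl ether, C2 aldehyde)
Conditions: NBS, Me2S, CH2Cl2, 0 °C → rt
Reagents that add atoms: N-bromosuccinimide, O=C1CCC(=O)N1Br
Why: The Corey–Kim-type bromosulfonium reagent activates the carbinol and bromide attacks C17 with allylic transposition (SN2′), which should give the more stable (Z)-2-(bromomethyl)alk-2-enoate (CH2Br cis to C14) under conditions that spare the enal and the silyl ether.

Step 14
Reactants: 20 open-chain 2-(bromomethyl)enoate enal
Product: 22 macrocyclic (1S,2S,13S)-C2-hydroxy α-methylene ester (14-membered ring; 3E,7Z,11E; C13 silyl ether), via allylchromium species 21 (not isolated)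
Conditions: CrCl2 (6 equiv), the appropriate enantiomer of 1,8-bis(4-isopropyl-4,5-dihydro-1,3-oxazol-2-yl)-3,6-diphenyl-9H-carbazole (6.5 equiv), iPr2NEt, THF, rt; 20 added by syringe pump over 12 h (final 2 mM); aqueous sodium serinate work-up
Reagents that add atoms: none
Why: Two equivalents of CrCl2 (divalent chromium) reduce the C17–Br bond to the trivalent allylchromium 21, which adds to the C2 aldehyde through a closed six-membered chair (SE2′), so the new bond is C1–C2 and the alkene moves out to C15=C17; this is the chromium-mediated (Nozaki–Hiyama-type) carbonyl allylation by 2-(bromomethyl)alkenoates, run intramolecularly. The 14-membered carbocycle, the only ring formed here, closes by 14-exo-trig attack of C1 on the enal carbonyl under high dilution. C2 is set by the face of the enal that is attacked: with the enal chain equatorial in the chair, the chiral tridentate ligand on chromium has to expose the Re face, which gives (2S), and the remote C13 silyloxy branch on C14 is expected to add little bias of its own. C1 follows from the allyl geometry (C14 cis to the CH2Cr carbon and axial in the chair, hence the 1,2-syn adduct drawn); it is of no consequence, since step 18 makes C1 trigonal and the C1 epimer would be carried on in the same way. The step needs attack through C1 rather than C17, 1,2- rather than 1,4-addition to the enal, and tolerance of two methyl esters and the silyl ether; the cyclic transition state secures the first, the oxophilic chromium centre the second, and the low basicity of allylchromium toward esters the third.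

Step 15
Reactants: 22 macrocyclic hydroxy ester
Product: 23 cis-fused (1S,2S,13S)-α-methylene-γ-lactone with C13 silyl ether
Conditions: PPTS (cat.), toluene, 60 °C
Reagents that add atoms: none
Why: Acid-catalysed intramolecular transesterification, in which the C2 hydroxyl closes the five-membered lactone onto the C16 ester (5-exo-trig) with loss of methanol; the mild acid should leave the allylic C2–O bond, the silyl ether and the remote C19 ester intact.

Step 16
Reactants: 23 α-methylene lactone silyl ether
Product: 24 (1S,2S,13S)-α-methylene lactone C13 alcohol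
Conditions: HF·pyridine, pyridine, THF, 0 °C → rt
Reagents that add atoms: none
Why: Buffered fluoride desilylation frees the C13 alcohol without exposing the α-methylene lactone to base or nucleophiles.

Step 17
Reactants: 24 C13 alcohol
Product: 25 (1S,2S,13S)-α-methylene lactone C13 acetate
Conditions: Ac2O, pyridine, DMAP (cat.), CH2Cl2, 0 °C → rt
Reagents that add atoms: acetic anhydride, CC(=O)OC(C)=O
Why: DMAP-catalysed acylation of the secondary allylic alcohol installs the C13 acetate with retention of configuration.

Step 18
Reactants: 25 α-methylene lactone acetate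
Product: 26 16-oxosarcoglaucol acetate
Conditions: RhCl3·3H2O (10 mol %), EtOH, 70 °C
Reagents that add atoms: none
Why: Transition-metal-catalysed alkene isomerisation, in which a rhodium hydride adds to the exocyclic C15=C17 alkene and β-hydride elimination toward C1 gives the more stable tetrasubstituted conjugated C1=C15 butenolide; C1 becomes trigonal, C2 and C13 are not involved and the trisubstituted ring alkenes are too hindered to migrate.

**Compound list**

1 | geranyl acetate | CC(C)=CCC/C(C)=C/COC(C)=O | starting material
2 | racemic 6,7-epoxygeranyl acetate | CC1(C)OC1CC/C(C)=C/COC(C)=O | intermediate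
3 | (4E)-6-acetoxy-4-methylhex-4-enal | O=CCC/C(C)=C/COC(C)=O | intermediate
4 | methyl bis(2,2,2-trifluoroethyl)phosphonoacetate | COC(=O)CP(=O)(OCC(F)(F)F)OCC(F)(F)F | starting material
5 | 3-bromo-1,1-dimethoxypropane | BrCCC(OC)OC | starting material
6 | methyl 2-[bis(2,2,2-trifluoroethoxy)phosphoryl]-5,5-dimethoxypentanoate (racemic) | COC(=O)C(CCC(OC)OC)P(=O)(OCC(F)(F)F)OCC(F)(F)F | intermediate
7 | methyl (2Z,6E)-8-acetoxy-2-(3,3-dimethoxypropyl)-6-methylocta-2,6-dienoate | COC(=O)/C(CCC(OC)OC)=C\CC/C(C)=C/COC(C)=O | intermediate
8 | methyl (2Z,6E)-8-acetoxy-6-methyl-2-(3-oxopropyl)octa-2,6-dienoate | COC(=O)/C(CCC=O)=C\CC/C(C)=C/COC(C)=O | intermediate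
9 | 2-(triphenylphosphoranylidene)propanal | CC(C=O)=P(c1ccccc1)(c1ccccc1)c1ccccc1 | starting material
10 | methyl (2Z,6E)-8-acetoxy-6-methyl-2-[(3E)-4-methyl-5-oxopent-3-en-1-yl]octa-2,6-dienoate | COC(=O)/C(CC/C=C(\C)C=O)=C\CC/C(C)=C/COC(C)=O | intermediate
11 | diisopinocampheylborinate ester of 12 | COC(=O)/C(CC/C=C(\C)[C@@H](OB([C@@H]1C[C@@H]2C[C@H]([C@H]1C)C2(C)C)[C@@H]1C[C@@H]2C[C@H]([C@H]1C)C2(C)C)CC=C)=C\CC/C(C)=C/COC(C)=O | intermediate
12 | methyl (2Z,6E)-8-acetoxy-2-[(3E,5S)-5-hydroxy-4-methylocta-3,7-dien-1-yl]-6-methylocta-2,6-dienoate | COC(=O)/C(CC/C=C(\C)[C@@H](O)CC=C)=C\CC/C(C)=C/COC(C)=O | intermediate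
13 | C13 TBS ether of 12 | COC(=O)/C(CC/C=C(\C)[C@@H](O[Si](C)(C)C(C)(C)C)CC=C)=C\CC/C(C)=C/COC(C)=O | intermediate
14 | C2 allylic alcohol (C13 TBS ether) | COC(=O)/C(CC/C=C(\C)[C@@H](O[Si](C)(C)C(C)(C)C)CC=C)=C\CC/C(C)=C/CO | intermediate
15 | C2 enal (C13 TBS ether, terminal alkene) | COC(=O)/C(CC/C=C(\C)[C@@H](O[Si](C)(C)C(C)(C)C)CC=C)=C\CC/C(C)=C/C=O | intermediate
16 | vicinal diol from the terminal alkene of 15 (carbinol epimers) | COC(=O)/C(CC/C=C(\C)[C@@H](O[Si](C)(C)C(C)(C)C)CC(O)CO)=C\CC/C(C)=C/C=O | intermediate
17 | methyl (2Z,6E)-2-[(3E,5S)-5-(tert-butyldimethylsilyloxy)-4-methyl-7-oxohept-3-en-1-yl]-6-methyl-8-oxoocta-2,6-dienoate | COC(=O)/C(CC/C=C(\C)[C@@H](O[Si](C)(C)C(C)(C)C)CC=O)=C\CC/C(C)=C/C=O | intermediate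
18 | methyl acrylate | C=CC(=O)OC | starting material
19 | Morita–Baylis–Hillman adduct (C1 carbinol epimers, 13S, C2 enal) | C=C(C(=O)OC)C(O)C[C@H](O[Si](C)(C)C(C)(C)C)/C(C)=C/CC/C(C(=O)OC)=C/CC/C(C)=C/C=O | intermediate
20 | open-chain (Z)-2-(bromomethyl)enoate enal (13S, C13 TBS ether) | BrC/C(C(=O)OC)=C\C[C@H](O[Si](C)(C)C(C)(C)C)/C(C)=C/CC/C(C(=O)OC)=C/CC/C(C)=C/C=O | intermediate
21 | allylchromium species from 20 (trivalent chromium, drawn as the dichloride without ligand and THF) | Cl[Cr](Cl)C/C(C(=O)OC)=C\C[C@H](O[Si](C)(C)C(C)(C)C)/C(C)=C/CC/C(C(=O)OC)=C/CC/C(C)=C/C=O | intermediate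
22 | macrocyclic (1S,2S,13S)-C2-hydroxy α-methylene ester, C13 TBS ether | COC(=O)/C1=C\CC/C(C)=C/[C@H](O)[C@H](C(=C)C(=O)OC)C[C@H](O[Si](C)(C)C(C)(C)C)/C(C)=C/CC1 | intermediate
23 | cis-fused (1S,2S,13S)-α-methylene-γ-lactone, C13 TBS ether | COC(=O)/C1=C\CC/C(C)=C/[C@@H]2OC(=O)C(=C)[C@@H]2C[C@H](O[Si](C)(C)C(C)(C)C)/C(C)=C/CC1 | intermediate
24 | (1S,2S,13S)-α-methylene-γ-lactone C13 alcohol | COC(=O)/C1=C\CC/C(C)=C/[C@@H]2OC(=O)C(=C)[C@@H]2C[C@H](O)/C(C)=C/CC1 | intermediate
25 | (1S,2S,13S)-α-methylene-γ-lactone C13 acetate | COC(=O)/C1=C\CC/C(C)=C/[C@@H]2OC(=O)C(=C)[C@@H]2C[C@H](OC(C)=O)/C(C)=C/CC1 | intermediate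
26 | 16-oxosarcoglaucol acetate (2S,13S) | COC(=O)/C1=C\CC/C(C)=C/[C@@H]2OC(=O)C(C)=C2C[C@H](OC(C)=O)/C(C)=C/CC1 | target

**Step count**

Total: 18 steps. Longest linear sequence: 17 steps (from 1 through steps 1, 2 and 4–18); step 3 prepares the phosphonate branch.

**Steps most likely to fail**

1. Step 14. The two faces of the enal may be attacked with little discrimination, since the ligand has to override a remote centre across a forming 14-membered ring, and intermolecular coupling may compete with closure. Fallback: C2 is set by ketone reduction instead of in the C–C bond formation. Setting out from 22 obtained as a mixture of C2 epimers, the allylic carbinol is oxidised with Dess–Martin periodinane buffered with NaHCO3 to the macrocyclic C2 ketone F1. This is reduced at −78 °C with catecholborane and the (S)-methyl oxazaborolidine (Corey–Bakshi–Shibata reduction), the C3=C4 alkenyl arm acting as the large group. This should return (2S)-configured 22 (as C1 epimers, which is immaterial), and the route continues with step 15.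

2. Step 18. The C13 allylic acetate may ionise or undergo ethanolysis under the acidic rhodium chloride conditions, or the migration may stall. Fallback: the alkene shift is moved in front of the acetate installation and run with a neutral ruthenium hydride in an aprotic solvent. Setting out from 23, RuHCl(CO)(PPh3)3 (cat.) in toluene at 80 °C should give the butenolide silyl ether F2. HF·pyridine then frees the butenolide alcohol F3, and Ac2O/pyridine acetylates it to arrive at 26.

3. Step 12. The acrylate addition may be slow, leaving the C2 enal exposed to the amine long enough for competing addition or E/Z erosion. Fallback: the enal is unmasked only after the acrylate addition. Setting out from 13 (C2 still an acetate), OsO4/NMO and then NaIO4 give the acetoxy aldehyde F4. DABCO and methyl acrylate give the acetoxy acrylate adduct F5, with a single aldehyde present. K2CO3 in MeOH at 0 °C gives the hydroxy acrylate adduct F6. MnO2 then oxidises only the primary allylic alcohol, the electron-poor secondary carbinol next to the acrylate being inert to it, and the route is rejoined at 19.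

**Further compounds**

F1 | step 14 | macrocyclic C2 ketone (C1 epimers, 13S, C13 TBS ether) | COC(=O)/C1=C\CC/C(C)=C/C(=O)C(C(=C)C(=O)OC)C[C@H](O[Si](C)(C)C(C)(C)C)/C(C)=C/CC1
F2 | step 18 | butenolide silyl ether (2S,13S; C1=C15) | COC(=O)/C1=C\CC/C(C)=C/[C@@H]2OC(=O)C(C)=C2C[C@H](O[Si](C)(C)C(C)(C)C)/C(C)=C/CC1
F3 | step 18 | butenolide alcohol (2S,13S; C13 OH) | COC(=O)/C1=C\CC/C(C)=C/[C@@H]2OC(=O)C(C)=C2C[C@H](O)/C(C)=C/CC1
F4 | step 12 | acetoxy aldehyde (C1 aldehyde, C2 acetate, C13 TBS ether) | COC(=O)/C(CC/C=C(\C)[C@@H](O[Si](C)(C)C(C)(C)C)CC=O)=C\CC/C(C)=C/COC(C)=O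
F5 | step 12 | acetoxy acrylate adduct (C1 carbinol epimers, C2 acetate) | C=C(C(=O)OC)C(O)C[C@H](O[Si](C)(C)C(C)(C)C)/C(C)=C/CC/C(C(=O)OC)=C/CC/C(C)=C/COC(C)=O
F6 | step 12 | hydroxy acrylate adduct (C1 carbinol epimers, C2 alcohol) | C=C(C(=O)OC)C(O)C[C@H](O[Si](C)(C)C(C)(C)C)/C(C)=C/CC/C(C(=O)OC)=C/CC/C(C)=C/CO
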